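The carbocycle is disconnected to a ring with a mirror plane: stripped of Br and of the methyl on C1′, the six-membered carbinol ring (C1′–OH, C2′–Br, C4′–H) is simply a 4-substituted cyclohexanone, and the target carries Br, CH3 and the dienyl chain equatorially. One organocatalytic operation, α-bromination of commercial ethyl 4-oxocyclohexanecarboxylate via a chiral enamine, picks one of its two enantiotopic CH2 groups and so fixes C2′. Methyl delivery trans to bromine and acid equilibration at C4′ pass that configuration on to the other two ring centres. A Suzuki coupling of the ring alkenylboronate with an (S)-linalool-derived oxane alkenyl iodide completes the diene.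

Key step: step 1

Remark: the amine enantiomer in step 1 is the one that gives the configuration drawn.
Remark: the products of steps 1–3 are pairs of epimers at the ring carbon that carries the ester or acyl group (the later C4′), so their SMILES leave that centre open (the ozonide of step 7 likewise at its acetal carbon); for the step 1 product the pair is CCOC(=O)[C@H]1CCC(=O)[C@H](Br)C1 (trans, 1S,3R) and CCOC(=O)[C@@H]1CCC(=O)[C@H](Br)C1 (cis, 1R,3R).
Remark: (S)-linalool of high enantiomeric purity is taken as purchased; the amine catalyst (from enantiopure 1,2-diphenylethane-1,2-diamine and formaldehyde) and the dibromodienone (from 2,6-di-tert-butylphenol and Br2) are auxiliary reagents from one-step preparations and are not counted as steps.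

Step 1
Reactants: 1 ethyl 4-oxocyclohexane-1-carboxylate
Product: 2 ethyl (3R)-3-bromo-4-oxocyclohexane-1-carboxylate (pair of C1 epimers: trans 1S,3R and cis 1R,3R)
Conditions: trans-4,5-diphenylimidazolidine (20 mol %; enantiomer chosen for the 3R bromide), PhCO2H (20 mol %), 4,4-dibromo-2,6-di-tert-butylcyclohexa-2,5-dienone (1.0 equiv), THF, −30 °C; cold filtration through silica, used at once
Reagents that add atoms: 4,4-dibromo-2,6-di-tert-butylcyclohexa-2,5-dienone, CC(C)(C)C1=CC(Br)(Br)C=C(C(C)(C)C)C1=O
Why: The amine condenses with the ketone to an enamine toward one of the two enantiotopic α-CH2 groups, its C2-symmetric phenyl groups leave one face of the enamine carbon open to the dienone, which hands over Br+ and aromatizes to the phenol, and hydrolysis of the α-bromo iminium ion returns the catalyst; the closest known reaction type is the amine-catalysed enantioselective α-bromination of cyclic ketones with this dienone, together with enamine desymmetrization of 4-substituted cyclohexanones. No ring is closed and one C–Br bond is made. The C–Br centre C3 (later C2′) is set by the catalyst alone, since in the mirror-symmetric substrate attack on the catalyst-preferred face of either methylene gives the same 3R descriptor. C1 (later C4′) becomes stereogenic only because the mirror plane is lost; axial attack on the half-chair with an equatorial ester should make the trans epimer the main one, and the cis/trans relation is unimportant because step 4 re-equilibrates this centre. The step needs mono-bromination on one enamine face, which the achirality of 1 (no substrate bias to fight), one equivalent of bromine donor and −30 °C should secure. Since enolization of 2 would turn 3R into 3S and lower the enantiomeric purity of the whole ring, 2 is not stored but taken cold into step 2.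

Step 2
Reactants: 2 ethyl (3R)-3-bromo-4-oxocyclohexane-1-carboxylate (pair of C1 epimers)
Product: 3 ethyl (3R,4S)-3-bromo-4-hydroxy-4-methylcyclohexane-1-carboxylate (pair of C1 epimers)
Conditions: MeMgBr, CeCl3, THF, −78 °C; aq NH4Cl
Reagents that add atoms: methylmagnesium bromide, C[Mg]Br
Why: Organocerium 1,2-addition, weakly basic so that neither the ester nor the labile C–Br centre is touched, should deliver methyl anti-periplanar to the C–Br bond of the axial-bromine conformer or equatorially beside an equatorial bromine, in both cases trans to bromine, which sets the carbinol as 4S with OH cis to Br, the outcome known for methyl Grignard additions to 2-halocyclohexanones.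

Step 3
Reactants: 3 ethyl (3R,4S)-3-bromo-4-hydroxy-4-methylcyclohexane-1-carboxylate (pair of C1 epimers)
Product: 5 1-[(3R,4S)-3-bromo-4-hydroxy-4-methylcyclohexyl]ethan-1-one (pair of C1 epimers), via Weinreb amide 4 (not isolated)
Conditions: MeNHOMe·HCl, i-PrMgCl, THF, −20 °C; then MeMgBr, −20 → 0 °C; aq NH4Cl
Reagents that add atoms: N,O-dimethylhydroxylamine hydrochloride, CNOC.Cl (its atoms stay in 4 only); methylmagnesium bromide, C[Mg]Br
Why: Magnesium-amide aminolysis of the ester gives the N-methoxy-N-methylamide 4, whose chelated tetrahedral adduct with MeMgBr survives until work-up and so stops at the ketone (Weinreb ketone synthesis run in one flask), while one further equivalent of i-PrMgCl is spent on the hydroxyl, whose magnesium alkoxide is cis to bromine and cannot close an epoxide, and no stereocentre is touched.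

Step 4
Reactants: 5 1-[(3R,4S)-3-bromo-4-hydroxy-4-methylcyclohexyl]ethan-1-one (pair of C1 epimers)
Product: 6 1-[(1R,3R,4S)-3-bromo-4-hydroxy-4-methylcyclohexyl]ethan-1-one
Conditions: TsOH·H2O (cat.), CH2Cl2, 40 °C; minor C1 epimer separated and resubmitted
Reagents that add atoms: none
Why: Acid-catalysed enolization toward the ring carbon (thermodynamic epimerization of an α-stereocentre) lets C1 settle in the 1R configuration, the only one in which acetyl, bromine and methyl are all equatorial, while the neutral enol is too poor a nucleophile to displace the γ-bromide and the carbinol, deactivated by its gauche β-bromine, should not ionize.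

Step 5
Reactants: 6 1-[(1R,3R,4S)-3-bromo-4-hydroxy-4-methylcyclohexyl]ethan-1-one
Product: 7 (1S,2R,4R)-2-bromo-1-methyl-4-[(E)-1-(4,4,5,5-tetramethyl-1,3,2-dioxaborolan-2-yl)prop-1-en-2-yl]cyclohexan-1-ol
Conditions: CH2(Bpin)2 (2.3 equiv), lithium 2,2,6,6-tetramethylpiperidide (2.2 equiv), THF, 0 °C; then 6, −78 °C → rt
Reagents that add atoms: bis(4,4,5,5-tetramethyl-1,3,2-dioxaborolan-2-yl)methane, CC1(C)OB(CB2OC(C)(C)C(C)(C)O2)OC1(C)C
Why: Boron–Wittig olefination, in which the lithiated gem-diboronate (its first equivalent consumed by the hydroxyl) adds to the ketone and the β-alkoxide expels one boryl group syn as a borate, should leave the remaining Bpin trans to the bulky ring and cis to methyl (E), the selectivity known for branched methyl ketones, and the stabilized carbanion should add faster than it enolizes.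

Step 6
Reactants: 8 (S)-linalool, (3S)-3,7-dimethylocta-1,6-dien-3-ol
Product: 9 (3R,6S)-3-bromo-6-ethenyl-2,2,6-trimethyloxane
Conditions: 2,4,4,6-tetrabromocyclohexa-2,5-dienone, CH3NO2, 0 °C → rt; chromatography
Reagents that add atoms: 2,4,4,6-tetrabromocyclohexa-2,5-dienone, O=C1C(Br)=CC(Br)(Br)C=C1Br
Why: Bromoetherification, in which the bromonium ion of the trisubstituted alkene is opened by the tertiary hydroxyl at its more substituted carbon through a chair (6-endo, anti addition), leaves the quaternary centre of linalool untouched and forms the C–Br centre with little bias, so the wanted isomer (Br and ethenyl both equatorial) has to be separated from its C3 epimer and from 5-exo oxolanes, as is known for linalool.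

Step 7
Reactants: 9 (3R,6S)-3-bromo-6-ethenyl-2,2,6-trimethyloxane
Product: 11 (2S,5R)-5-bromo-2,6,6-trimethyloxane-2-carbaldehyde, via ozonide 10 (not isolated)
Conditions: O3, CH2Cl2, −78 °C; then Me2S, −78 °C → rt
Reagents that add atoms: ozone, [O-][O+]=O
Why: Ozonolysis with reductive work-up cleaves the only alkene by way of ozonide 10, the α-carbon being quaternary and unable to epimerize and the C–Br bond being inert.

Step 8
Reactants: 11 (2S,5R)-5-bromo-2,6,6-trimethyloxane-2-carbaldehyde
Product: 12 (3R,6S)-3-bromo-6-[(E)-2-iodoethenyl]-2,2,6-trimethyloxane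
Conditions: CHI3, CrCl2, THF/1,4-dioxane, 0 °C → rt
Reagents that add atoms: iodoform, IC(I)I
Why: Takai iodo-olefination, in which the gem-dichromium species from CHI3 and CrCl2 adds to the aldehyde and eliminates anti, should give the E iodoalkene, the tertiary α-carbon reinforcing E, while CrCl2 leaves an unactivated secondary bromide alone.

Step 9
Reactants: 7 (1S,2R,4R)-2-bromo-1-methyl-4-[(E)-1-(4,4,5,5-tetramethyl-1,3,2-dioxaborolan-2-yl)prop-1-en-2-yl]cyclohexan-1-ol; 12 (3R,6S)-3-bromo-6-[(E)-2-iodoethenyl]-2,2,6-trimethyloxane
Product: 13 (1S,2R,4R)-2-bromo-4-[(2E,4E)-5-[(2S,5R)-5-bromo-2,6,6-trimethyloxan-2-yl]penta-2,4-dien-2-yl]-1-methylcyclohexan-1-ol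
Conditions: Pd(dppf)Cl2 (5 mol %), K3PO4, degassed THF/H2O, rt → 40 °C
Reagents that add atoms: none
Why: In this Suzuki–Miyaura coupling zerovalent palladium should insert into the alkenyl C–I bond far faster than into the two unactivated secondary C–Br bonds, the phosphate-activated boronate transmetalates and reductive elimination joins the two sp2 carbons with retention at both alkenes, giving the (2E,4E)-diene without touching any stereocentre or the free tertiary hydroxyl.

Compound list
1 | ethyl 4-oxocyclohexane-1-carboxylate | CCOC(=O)C1CCC(=O)CC1 | starting material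
2 | ethyl (3R)-3-bromo-4-oxocyclohexane-1-carboxylate, pair of C1 epimers (trans 1S,3R and cis 1R,3R) | CCOC(=O)C1CCC(=O)[C@H](Br)C1 | intermediate
3 | ethyl (3R,4S)-3-bromo-4-hydroxy-4-methylcyclohexane-1-carboxylate, pair of C1 epimers | CCOC(=O)C1CC[C@](C)(O)[C@H](Br)C1 | intermediate
4 | (3R,4S)-3-bromo-4-hydroxy-N-methoxy-N,4-dimethylcyclohexane-1-carboxamide (Weinreb amide), pair of C1 epimers | CON(C)C(=O)C1CC[C@](C)(O)[C@H](Br)C1 | intermediate
5 | 1-[(3R,4S)-3-bromo-4-hydroxy-4-methylcyclohexyl]ethan-1-one, pair of C1 epimers | CC(=O)C1CC[C@](C)(O)[C@H](Br)C1 | intermediate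
6 | 1-[(1R,3R,4S)-3-bromo-4-hydroxy-4-methylcyclohexyl]ethan-1-one | CC(=O)[C@@H]1CC[C@](C)(O)[C@H](Br)C1 | intermediate
7 | (1S,2R,4R)-2-bromo-1-methyl-4-[(E)-1-(4,4,5,5-tetramethyl-1,3,2-dioxaborolan-2-yl)prop-1-en-2-yl]cyclohexan-1-ol | C/C(=C\B1OC(C)(C)C(C)(C)O1)[C@@H]1CC[C@](C)(O)[C@H](Br)C1 | intermediate
8 | (S)-linalool, (3S)-3,7-dimethylocta-1,6-dien-3-ol | C=C[C@@](C)(O)CCC=C(C)C | starting material
9 | (3R,6S)-3-bromo-6-ethenyl-2,2,6-trimethyloxane | C=C[C@]1(C)CC[C@@H](Br)C(C)(C)O1 | intermediate
10 | (2S,5R)-5-bromo-2,6,6-trimethyl-2-(1,2,4-trioxolan-3-yl)oxane (ozonide, both epimers at the trioxolane carbon) | O1OCOC1[C@]2(C)CC[C@@H](Br)C(C)(C)O2 | intermediate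
11 | (2S,5R)-5-bromo-2,6,6-trimethyloxane-2-carbaldehyde | O=C[C@]1(C)CC[C@@H](Br)C(C)(C)O1 | intermediate
12 | (3R,6S)-3-bromo-6-[(E)-2-iodoethenyl]-2,2,6-trimethyloxane | I/C=C/[C@]1(C)CC[C@@H](Br)C(C)(C)O1 | intermediate
13 | (1S,2R,4R)-2-bromo-4-[(2E,4E)-5-[(2S,5R)-5-bromo-2,6,6-trimethyloxan-2-yl]penta-2,4-dien-2-yl]-1-methylcyclohexan-1-ol | C/C(=C\C=C\[C@]1(C)CC[C@@H](Br)C(C)(C)O1)[C@@H]1CC[C@](C)(O)[C@H](Br)C1 | target

Total step count: 9. Longest linear sequence: 6 (steps 1–5 and 9, from 1); the oxane branch (steps 6–8) joins in step 9.

Steps most likely to fail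

Step 1. What may go wrong is incomplete discrimination of the enamine faces by the amine, and loss of configuration at the C–Br carbon through enolization of the product during reaction or work-up. The fallback sets out from 1 and returns at 2. Compound 1 is deprotonated enantioselectively with a chiral lithium amide (lithium bis[(R)-1-phenylethyl]amide or its enantiomer, chosen to remove the proton that leads to the 1S series) in the presence of Me3SiCl (THF, −100 °C). This gives the silyl enol ether ethyl (1S)-4-[(trimethylsilyl)oxy]cyclohex-3-ene-1-carboxylate F1. N-Bromosuccinimide (THF, −78 °C) then brominates F1 axially on the half-chair with an equatorial ester, which should give the trans (1S,3R) epimer of 2, taken directly into step 2. In this variant the absolute configuration comes from the choice of methylene and the bromine face from axial attack, so any cis bromide would belong to the mirror-image series and must remain minor.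

Step 5. What may go wrong is deprotonation of the hindered ketone in place of addition (the ring-side enolate could then expel bromide), or incomplete E selectivity. The fallback sets out from 6 and 11 and returns at 13, reversing the polarity of the union with non-basic chromium reagents. Takai olefination of 6 (CHI3, CrCl2, THF) should give (1S,2R,4R)-2-bromo-4-[(E)-1-iodoprop-1-en-2-yl]-1-methylcyclohexan-1-ol F2, with the Z isomer removed by chromatography. Aldehyde 11 is converted with Cl2CHBpin, CrCl2 and LiI (THF) into 2-[(E)-2-[(2S,5R)-5-bromo-2,6,6-trimethyloxan-2-yl]ethenyl]-4,4,5,5-tetramethyl-1,3,2-dioxaborolane F3. Suzuki coupling of F2 with F3 under the conditions of step 9 gives 13.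

Step 3. What may go wrong is loss of bromide while basic magnesium reagents are present (an ester or amide enolate closing a three-membered ring onto C3, or alkoxide-driven ring contraction), and slow aminolysis of the hindered ester. The fallback sets out from 3 and returns at 5 by a redox detour in place of acyl substitution. i-Bu2AlH (CH2Cl2, −78 °C) reduces the ester to (3R,4S)-3-bromo-4-hydroxy-4-methylcyclohexane-1-carbaldehyde F4. MeMgBr with CeCl3 (THF, −78 °C) gives (1S,2R)-2-bromo-4-(1-hydroxyethyl)-1-methylcyclohexan-1-ol F5. Dess–Martin periodinane (CH2Cl2, NaHCO3) oxidizes the secondary alcohol, leaving the tertiary one, to 5.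

Further compounds
F1 | step 1 | ethyl (1S)-4-[(trimethylsilyl)oxy]cyclohex-3-ene-1-carboxylate | CCOC(=O)[C@H]1CCC(O[Si](C)(C)C)=CC1
F2 | step 5 | (1S,2R,4R)-2-bromo-4-[(E)-1-iodoprop-1-en-2-yl]-1-methylcyclohexan-1-ol | C/C(=C\I)[C@@H]1CC[C@](C)(O)[C@H](Br)C1
F3 | step 5 | 2-[(E)-2-[(2S,5R)-5-bromo-2,6,6-trimethyloxan-2-yl]ethenyl]-4,4,5,5-tetramethyl-1,3,2-dioxaborolane | CC1(C)OB(/C=C/[C@]2(C)CC[C@@H](Br)C(C)(C)O2)OC1(C)C
F4 | step 3 | (3R,4S)-3-bromo-4-hydroxy-4-methylcyclohexane-1-carbaldehyde, pair of C1 epimers | O=CC1CC[C@](C)(O)[C@H](Br)C1
F5 | step 3 | (1S,2R)-2-bromo-4-(1-hydroxyethyl)-1-methylcyclohexan-1-ol, mixture at C4 and at the side-chain carbinol | CC(O)C1CC[C@](C)(O)[C@H](Br)C1
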